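**Convention:** Daucane numbering is used throughout (C1 quaternary methyl carbon, C2 secondary carbinol, C4 isopropyl carbinol, C5 ring-fusion CH, C6 and C10 ester carbinols, C8/C9 epoxide). β is the face of the C1 methyl group and α the opposite face; "cis-daucane" means 1β-methyl, 5β-H.
**Assumption:** Commercial (R)-(−)-terpinen-4-ol is used in enantiopure form.

## Retrosynthetic overview

- Target ⇒ desilylation and double angeloylation of an 8β,9β-epoxy-cis-daucane-4α,6β,10β-triol. The three C–O bonds at C10, C9 and C8 come from one key operation on a Δ9-cycloheptene: singlet-oxygen ene reaction plus titanium-mediated oxygen transfer.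
- Seven-membered ring (formed last) ⇒ ring-closing metathesis of a cyclopentane carrying a vinyl group at C1 and a 1-hydroxy-3-methylpent-4-enyl chain at C5; the chain ⇒ nickel-catalysed homoallylation of a cyclopentanecarbaldehyde with isoprene.
- Quaternary C1 ⇒ hydroxyl-directed conjugate vinylation of a γ-hydroxy cyclopentene carbaldehyde (proposed new boron-tethered method).
- Five-membered ring (formed first) ⇒ ozonolysis/aldol ring contraction of cis-p-menth-1-ene-4,6-diol ⇐ SeO2 allylic hydroxylation of (R)-(−)-terpinen-4-ol, which supplies the C4 carbinol and the isopropyl group.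
- Ring order: cyclohexene (bought) → cyclopentene → cycloheptene → epoxide.

## Route

Step 1
Reactants: 1 (R)-(−)-terpinen-4-ol
Product: 2 (1S,3S)-4-methyl-1-(propan-2-yl)cyclohex-4-ene-1,3-diol
Conditions: SeO2 (0.5 equiv), tBuOOH (2.5 equiv), CH2Cl2, 23 °C
Reagents that add atoms: tert-butyl hydroperoxide, CC(C)(C)OO (oxygen relayed by SeO2, O=[Se]=O)
Why: Sharpless–Umbreit SeO2/tBuOOH allylic hydroxylation (ene reaction then 2,3-sigmatropic shift) follows the Guillemonat rule and oxidises the ring CH2 next to the methyl-bearing alkene carbon, and the oxygen is delivered pseudoaxially on the half-chair with equatorial isopropyl, that is cis to the axial tertiary hydroxyl, which sets the future C2 as 2α.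

Step 2
Reactants: 2 (1S,3S)-4-methyl-1-(propan-2-yl)cyclohex-4-ene-1,3-diol
Product: 4 (3S,5S)-3,5-dihydroxy-2-methyl-5-(propan-2-yl)cyclopent-1-ene-1-carbaldehyde, via keto aldehyde 3 (not isolated)
Conditions: O3, CH2Cl2/MeOH, −78 °C; Me2S, −78 → 23 °C; then piperidine (0.2 equiv), AcOH (0.2 equiv), PhMe, 50 °C
Reagents that add atoms: ozone, [O-][O+]=O
Why: Ozonolysis of the trisubstituted ring alkene gives a 1,6-keto aldehyde whose aldehyde-derived enamine adds to the methyl ketone in a 5-(enolexo)-exo-trig aldol condensation (the limonene-type ring contraction), giving the cyclopentene carbaldehyde without touching the two carbinol stereocentres.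

Step 3
Reactants: 4 (3S,5S)-3,5-dihydroxy-2-methyl-5-(propan-2-yl)cyclopent-1-ene-1-carbaldehyde; 5 dibutyl ethenylboronate
Product: 8 (1S,2R,3S,5S)-2-ethenyl-3,5-dihydroxy-2-methyl-5-(propan-2-yl)cyclopentane-1-carbaldehyde, via boronate ester 6 (not isolated), via boron enolate 7 (not isolated)
Conditions: 5 (1.5 equiv), 4 Å MS, PhMe, 23 → 80 °C; then pH 7 phosphate buffer
Reagents that add atoms: dibutyl ethenylboronate (5), C=CB(OCCCC)OCCCC
Why: Proposed new method: transesterification anchors the vinylboron unit on the allylic C2 hydroxyl, the s-cis formyl oxygen then coordinates boron to give a tetracoordinate boronate whose vinyl group migrates to the β-carbon C1 through a six-membered chair-like transition state on the face of the C2 oxygen (also the face anti to isopropyl), so the quaternary centre forms with vinyl cis to both hydroxyls, and hydrolysis of the boron enolate protonates C5 to the more stable aldehyde trans to isopropyl; the closest known reaction types are the Petasis borono-Mannich reaction (hydroxyl-tethered boronate transfer) and the diol-boronate conjugate alkenylation of enones, neither shown for an enal or for building a quaternary carbon by delivery from a neighbouring hydroxyl.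

Step 4
Reactants: 8 (1S,2R,3S,5S)-2-ethenyl-3,5-dihydroxy-2-methyl-5-(propan-2-yl)cyclopentane-1-carbaldehyde
Product: 9 (1S,2R,3S,5S)-2-ethenyl-5-hydroxy-2-methyl-5-(propan-2-yl)-3-[(triethylsilyl)oxy]cyclopentane-1-carbaldehyde
Conditions: Et3SiCl (1.2 equiv), imidazole, CH2Cl2, 0 °C
Reagents that add atoms: chlorotriethylsilane, CC[Si](Cl)(CC)CC
Why: Chemoselective silyl ether formation at the secondary C2 hydroxyl in the presence of the tertiary C4 hydroxyl masks the one secondary alcohol that must stay unacylated, and no stereocentre is touched.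

Step 5
Reactants: 9 (1S,2R,3S,5S)-2-ethenyl-5-hydroxy-2-methyl-5-(propan-2-yl)-3-[(triethylsilyl)oxy]cyclopentane-1-carbaldehyde; 10 isoprene
Product: 11 (1S,2R,3R,4S)-3-ethenyl-2-[(1R,3R)-1-hydroxy-3-methylpent-4-en-1-yl]-3-methyl-1-(propan-2-yl)-4-[(triethylsilyl)oxy]cyclopentan-1-ol
Conditions: Ni(acac)2 (10 mol %), isoprene (4 equiv), Et3B (2.4 equiv), THF, 23 °C
Reagents that add atoms: isoprene (10), C=CC(C)=C
Why: Tamaru nickel-catalysed homoallylation (zerovalent nickel couples C1 of isoprene with the aldehyde, Et3B serving as Lewis acid and hydride source) gives the bishomoallylic alcohol with its inherent 1,3-anti relation of C6–OH and C8–methyl, and the C4 hydroxyl (hydrogen bond or O–BEt2 chelate) holds the formyl oxygen so that attack comes from the face away from C1, setting C6 as R (6β) and thereby C8 as R (8α-methyl, 8β-H).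

Step 6
Reactants: 11 (1S,2R,3R,4S)-3-ethenyl-2-[(1R,3R)-1-hydroxy-3-methylpent-4-en-1-yl]-3-methyl-1-(propan-2-yl)-4-[(triethylsilyl)oxy]cyclopentan-1-ol
Product: 12 2α-(triethylsilyloxy)-cis-dauc-9-ene-4α,6β-diol (8α-methyl)
Conditions: second-generation Grubbs catalyst (H2IMes)(PCy3)Cl2Ru=CHPh (5 mol %), CH2Cl2 (5 mM), 40 °C
Reagents that add atoms: none
Why: Ring-closing olefin metathesis between the neopentyl vinyl group and the terminal alkene closes the cis-fused cycloheptene with loss of ethene, and no stereocentre is affected.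

Step 7
Reactants: 12 2α-(triethylsilyloxy)-cis-dauc-9-ene-4α,6β-diol (8α-methyl)
Product: 14 8β,9β-epoxy-2α-(triethylsilyloxy)-cis-daucane-4α,6β,10β-triol, via allylic hydroperoxide 13 (not isolated)
Conditions: O2, hν (visible light), tetraphenylporphyrin (cat.), Ti(OiPr)4 (20 mol %), 4 Å MS, CH2Cl2, 0 → 23 °C
Reagents that add atoms: dioxygen, O=O
Why: The Schenck ene reaction of singlet oxygen can abstract only the 8β-hydrogen (C1 has none), so oxygen is delivered suprafacially to C10 on the convex β face with shift of the alkene to C8=C9, and the titanium-bound allylic hydroperoxide then transfers its distal oxygen to the same face of the new alkene (Adam hydroxy-epoxidation, hydroxyl-directed as in the Sharpless epoxidation), which sets C10, C9 and C8.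

Step 8
Reactants: 14 8β,9β-epoxy-2α-(triethylsilyloxy)-cis-daucane-4α,6β,10β-triol; 15 angelic acid
Product: 17 6β,10β-bis(angeloyloxy)-8β,9β-epoxy-2α-(triethylsilyloxy)-cis-daucan-4α-ol, via monoangelate 16 (not isolated)
Conditions: 15 (6 equiv), 2,4,6-Cl3C6H2COCl (6 equiv), Et3N (12 equiv), PhMe, 23 → 75 °C
Reagents that add atoms: angelic acid (15), C/C=C(/C)C(=O)O
Why: Yamaguchi-type mixed-anhydride esterification without DMAP acylates the two secondary alcohols without Z to E isomerisation of the angelate, the tertiary C4 hydroxyl and the silyl ether do not react, and no stereocentre is touched.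

Step 9
Reactants: 17 6β,10β-bis(angeloyloxy)-8β,9β-epoxy-2α-(triethylsilyloxy)-cis-daucan-4α-ol
Product: 18 6β,10β-bis(angeloyloxy)-8β,9β-epoxy-cis-daucane-2α,4α-diol (1R,2S,4S,5R,6R,8S,9R,10R; CNP0265715.2)
Conditions: Et3N·3HF, THF/MeCN, 23 °C
Reagents that add atoms: none
Why: Fluoride-mediated desilylation of the triethylsilyl ether under near-neutral conditions leaves the epoxide and both angelates intact and reveals the 2α-hydroxyl.

## Compound list

1 | (R)-(−)-terpinen-4-ol, (1R)-4-methyl-1-(propan-2-yl)cyclohex-3-en-1-ol | CC1=CC[C@@](O)(C(C)C)CC1 | starting material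
2 | (1S,3S)-4-methyl-1-(propan-2-yl)cyclohex-4-ene-1,3-diol (cis-p-menth-1-ene-4,6-diol) | CC1=CC[C@@](O)(C(C)C)C[C@@H]1O | intermediate
3 | (3R,5S)-3,5-dihydroxy-6-oxo-3-(propan-2-yl)heptanal (keto aldehyde) | CC(=O)[C@@H](O)C[C@](O)(C(C)C)CC=O | intermediate
4 | (3S,5S)-3,5-dihydroxy-2-methyl-5-(propan-2-yl)cyclopent-1-ene-1-carbaldehyde | O=CC1=C(C)[C@@H](O)C[C@]1(O)C(C)C | intermediate
5 | dibutyl ethenylboronate (vinylboronic acid dibutyl ester) | C=CB(OCCCC)OCCCC | starting material
6 | (3S,5S)-3-{[butoxy(ethenyl)boranyl]oxy}-5-hydroxy-2-methyl-5-(propan-2-yl)cyclopent-1-ene-1-carbaldehyde (boronate ester) | O=CC1=C(C)[C@@H](OB(C=C)OCCCC)C[C@]1(O)C(C)C | intermediate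
7 | boron enolate: seven-membered 1,3,2-dioxaborepine (B–OBu) joining the C2 oxygen and the enol oxygen of C6, C1 bearing methyl (β) and vinyl (α) | C=C[C@@]1(C)[C@@H]2C[C@](O)(C(C)C)C1=COB(OCCCC)O2 | intermediate
8 | (1S,2R,3S,5S)-2-ethenyl-3,5-dihydroxy-2-methyl-5-(propan-2-yl)cyclopentane-1-carbaldehyde | O=C[C@@H]1[C@@](O)(C(C)C)C[C@H](O)[C@]1(C)C=C | intermediate
9 | (1S,2R,3S,5S)-2-ethenyl-5-hydroxy-2-methyl-5-(propan-2-yl)-3-[(triethylsilyl)oxy]cyclopentane-1-carbaldehyde | O=C[C@@H]1[C@@](O)(C(C)C)C[C@H](O[Si](CC)(CC)CC)[C@]1(C)C=C | intermediate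
10 | isoprene | C=CC(C)=C | starting material
11 | (1S,2R,3R,4S)-3-ethenyl-2-[(1R,3R)-1-hydroxy-3-methylpent-4-en-1-yl]-3-methyl-1-(propan-2-yl)-4-[(triethylsilyl)oxy]cyclopentan-1-ol | O[C@H](C[C@@H](C)C=C)[C@@H]1[C@@](O)(C(C)C)C[C@H](O[Si](CC)(CC)CC)[C@]1(C)C=C | intermediate
12 | 2α-(triethylsilyloxy)-cis-dauc-9-ene-4α,6β-diol (8α-methyl) | O[C@@H]1C[C@@H](C)C=C[C@@]2(C)[C@@H](O[Si](CC)(CC)CC)C[C@](O)(C(C)C)[C@@H]12 | intermediate
13 | 10β-hydroperoxy-2α-(triethylsilyloxy)-cis-dauc-8-ene-4α,6β-diol (allylic hydroperoxide) | O[C@@H]1CC(C)=C[C@H](OO)[C@@]2(C)[C@@H](O[Si](CC)(CC)CC)C[C@](O)(C(C)C)[C@@H]12 | intermediate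
14 | 8β,9β-epoxy-2α-(triethylsilyloxy)-cis-daucane-4α,6β,10β-triol | O[C@@H]1C[C@]2(C)O[C@@H]2[C@H](O)[C@@]2(C)[C@@H](O[Si](CC)(CC)CC)C[C@](O)(C(C)C)[C@@H]12 | intermediate
15 | angelic acid, (Z)-2-methylbut-2-enoic acid | C/C=C(/C)C(=O)O | starting material
16 | 6β-angeloyloxy-8β,9β-epoxy-2α-(triethylsilyloxy)-cis-daucane-4α,10β-diol (monoangelate) | C/C=C(/C)C(=O)O[C@@H]1C[C@]2(C)O[C@@H]2[C@H](O)[C@@]2(C)[C@@H](O[Si](CC)(CC)CC)C[C@](O)(C(C)C)[C@@H]12 | intermediate
17 | 6β,10β-bis(angeloyloxy)-8β,9β-epoxy-2α-(triethylsilyloxy)-cis-daucan-4α-ol | C/C=C(/C)C(=O)O[C@@H]1C[C@]2(C)O[C@@H]2[C@H](OC(=O)/C(C)=C\C)[C@@]2(C)[C@@H](O[Si](CC)(CC)CC)C[C@](O)(C(C)C)[C@@H]12 | intermediate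
18 | 6β,10β-bis(angeloyloxy)-8β,9β-epoxy-cis-daucane-2α,4α-diol, (1R,2S,4S,5R,6R,8S,9R,10R) | C/C=C(/C)C(=O)O[C@@H]1C[C@]2(C)O[C@@H]2[C@H](OC(=O)/C(C)=C\C)[C@@]2(C)[C@@H](O)C[C@](O)(C(C)C)[C@@H]12 | target

## Step count and risks

Total step count: 9. Longest linear sequence: 9 steps (from 1; compounds 5, 10 and 15 are bought).

Steps most likely to fail:

**Step 3 (proposed boron-tethered conjugate vinylation).** The vinyl shift to a fully substituted enal β-carbon may not occur. The fallback uses known temporary-silicon-tether radical chemistry and sets out from 4. Compound 4 is silylated at the secondary hydroxyl with (1-bromoethenyl)chlorodimethylsilane and imidazole to give the (1-bromoethenyl)dimethylsilyl ether F1. Bu3SnH/AIBN (PhH, 80 °C) generates the α-silylvinyl radical, which closes 5-exo onto C1 of the enal from the oxygen-bearing face to give the cis-fused oxasilolane F2. Bu4NF (THF/DMF) then cleaves the Si–O bond and protodesilylates the alkenylsilane, and the route is rejoined at 8.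

**Step 5 (nickel-catalysed homoallylation).** Facial selectivity at C6 on this hindered β-hydroxy aldehyde may be low. The fallback sets out from 9 and replaces the reductive coupling with a chelation-controlled Grignard addition. Compound 9 is precomplexed with MgBr2·OEt2 (CH2Cl2, −78 °C) and treated with (S)-(2-methylbut-3-en-1-yl)magnesium bromide F3, made from (S)-4-bromo-3-methylbut-1-ene and magnesium. C8 then comes from the reagent and C6 from the Cram chelate, and the route is rejoined at 11.

**Step 7 (photooxygenation with titanium-mediated epoxidation).** The cis-disubstituted alkene may react too slowly or the product may over-oxidise. The fallback sets out from 12. mCPBA/NaHCO3 epoxidises the convex β face to give the 9β,10β-epoxide F4. Et2Al(TMP) (diethylaluminium 2,2,6,6-tetramethylpiperidide) isomerises it by syn removal of the 8β-hydrogen to the allylic alcohol F5 (10β-OH, C8=C9). VO(acac)2/tBuOOH hydroxyl-directed epoxidation then gives 14, where the route is rejoined.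

Further compounds
F1 | step 3 | (3S,5S)-3-{[(1-bromoethenyl)dimethylsilyl]oxy}-5-hydroxy-2-methyl-5-(propan-2-yl)cyclopent-1-ene-1-carbaldehyde | O=CC1=C(C)[C@@H](O[Si](C)(C)C(Br)=C)C[C@]1(O)C(C)C
F2 | step 3 | cis-fused oxasilolane (ring C2–O–SiMe2–C(=CH2)–C1) carrying 1β-methyl, 5α-formyl, 4α-hydroxy and 4β-isopropyl | O=C[C@@H]1[C@@](O)(C(C)C)C[C@@H]2O[Si](C)(C)C(=C)[C@]12C
F3 | step 5 | (S)-(2-methylbut-3-en-1-yl)magnesium bromide | Br[Mg]C[C@@H](C)C=C
F4 | step 7 | 9β,10β-epoxy-2α-(triethylsilyloxy)-cis-daucane-4α,6β-diol (8α-methyl) | O[C@@H]1C[C@@H](C)[C@@H]2O[C@@H]2[C@@]2(C)[C@@H](O[Si](CC)(CC)CC)C[C@](O)(C(C)C)[C@@H]12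
F5 | step 7 | 2α-(triethylsilyloxy)-cis-dauc-8-ene-4α,6β,10β-triol | O[C@@H]1CC(C)=C[C@H](O)[C@@]2(C)[C@@H](O[Si](CC)(CC)CC)C[C@](O)(C(C)C)[C@@H]12
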